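**Retrosynthetic overview**
- The C11'–OAc is made last by acetylation. The ArO–C1' bond comes from a Mitsunobu union of 4,5-dihydroxy-6-methoxyphthalide (through its more acidic 5-OH) with (2E,6E)-3,7,11-trimethyldodeca-2,6-diene-1,11-diol.
- C2'=C3' (E) comes from syn-methylalumination of a terminal enyne followed by CH2O. C3'–C4' comes from acetylide plus a homoallylic iodide.
- C6'=C7' (E) is the key step: a 1,2-shift of the C8'–C12' alkyl group from copper to C-5 of lithiated 2,3-dihydrofuran (C–O cleaved with inversion), then MeI.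
- Phthalide: p-cresol → 3,5-dibromo-4-hydroxybenzaldehyde → syringaldehyde → 5-hydroxyvanillin, then a new Mg-templated CH2O annulation that forms the C3–C3a bond and the lactone.
- Rings: the benzene ring is bought. The γ-lactone is the only ring formed (step 4). The dihydrofuran ring is opened in the key step.

Assumption: the target has no stereocentre, so "single enantiomer" is read as the single (2E,6E) isomer drawn.

**Step 1**
Reactants: 1 p-cresol (4-methylphenol)
Product: 4 3,5-dibromo-4-hydroxybenzaldehyde, via 2,6-dibromo-4-methylphenol 2 (not isolated), via 2,6-dibromo-4-(dibromomethyl)phenol 3 (not isolated)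
Conditions: Br2 (2.05 equiv), o-dichlorobenzene, 35 °C; Br2 (2.05 equiv), 155 °C; H2O, 100 °C
Reagents that add atoms: bromine, BrBr; water, O
Why: Electrophilic ortho,ortho'-dibromination of the phenol is followed at high temperature by radical benzylic dibromination and hydrolysis of the benzal bromide, which is the established one-pot p-cresol process.

**Step 2**
Reactants: 4 3,5-dibromo-4-hydroxybenzaldehyde
Product: 5 syringaldehyde (4-hydroxy-3,5-dimethoxybenzaldehyde)
Conditions: NaOMe (5 equiv), CuCl (20 mol %), DMF–MeOH, 110 °C; aq HCl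
Reagents that add atoms: sodium methoxide, C[O-].[Na+]
Why: Copper-catalysed Ullmann-type methoxylation replaces both aryl bromides, and the phenoxide and the aldehyde are inert to it.

**Step 3**
Reactants: 5 syringaldehyde
Product: 6 3,4-dihydroxy-5-methoxybenzaldehyde (5-hydroxyvanillin)
Conditions: AlCl3 (1.2 equiv), pyridine (4.5 equiv), CH2Cl2, reflux, 24 h; aq HCl
Reagents that add atoms: none
Why: In this phenoxide-directed Lewis-acid ether cleavage, Al bound to O-4 activates one of the two equivalent flanking OMe groups for SN2 attack by pyridine, and the Al catecholate so formed stops a second cleavage.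

**Step 4**
Reactants: 6 3,4-dihydroxy-5-methoxybenzaldehyde
Product: 9 4,5-dihydroxy-6-methoxyisobenzofuran-1(3H)-one, via hydroxymethyl aldehyde 7 (not isolated), via lactol 8 (not isolated)
Conditions: MgCl2 (3 equiv), Et3N (6 equiv), (CH2O)n (8 equiv), MeCN, 80 °C, 8 h; 2 M HCl
Reagents that add atoms: paraformaldehyde (as formaldehyde), C=O
Why: Proposed new method: the Mg catecholate of 6 can pass coordinated CH2O only to C-2, the one free position ortho to a Mg-bound oxygen, and the new benzylic alkoxide (7) adds to the neighbouring CHO to give lactolate 8, whose hydridic acetal C–H is handed to a second Mg-bound CH2O (Oppenauer/Tishchenko-type transfer, MeOH lost), so the former aldehyde carbon ends as the lactone C=O; any dialdehyde formed instead should converge on 9, because the Mg-chelated salicyl-type CHO at C-2 is the better hydride acceptor; the closest known reaction type is the MgCl2/Et3N/paraformaldehyde (Casnati–Skattebøl) ortho-formylation of phenols, where the same hydride transfer turns the salicyl alkoxide into the aldehyde.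

**Step 5**
Reactants: 10 5-chloropentan-2-one
Product: 11 5-chloro-2-methylpentan-2-ol
Conditions: MeMgBr (1.1 equiv), Et2O, −20 → 0 °C; aq NH4Cl
Reagents that add atoms: methylmagnesium bromide, C[Mg]Br
Why: This is a Grignard 1,2-addition to the ketone, kept cold so that the chloro alkoxide does not close to 2,2-dimethyltetrahydrofuran.

**Step 6 (key step)**
Reactants: 11 5-chloro-2-methylpentan-2-ol; 12 2,3-dihydrofuran
Product: 17 (E)-4,8-dimethylnon-3-ene-1,8-diol, via dilithio reagent 13 (not isolated), via 5-lithio-2,3-dihydrofuran 14 (not isolated), via mixed cuprate 15 (not isolated), via (Z)-alkenylcopper 16 (not isolated)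
Conditions: 11: n-BuLi (1.0 equiv), then Li powder, DTBB (5 mol %), THF, −78 °C; 12: t-BuLi (1.1 equiv), THF, −78 → 0 °C; CuBr·SMe2 (1.0 equiv), THF–Me2S, −78 °C, combine, → 0 °C to rt, 2 h; MeI (5 equiv), DMPU, 0 °C → rt; aq NH4Cl–NH3
Reagents that add atoms: iodomethane, CI
Why: In this Kocienski 1,2-metallate rearrangement of an α-alkoxyalkenyl cuprate, the alkyl ligand of 15 shifts from Cu to the adjacent C-5 anti to the departing ring oxygen (inversion at the sp2 carbon), so Cu in 16 sits cis to the CH2CH2OLi arm and its methylation with retention sets the E olefin (typically ≥95:5) while forming the C7'–C8' and C7'–CH3 bonds in one flask.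

**Step 7**
Reactants: 17 (E)-4,8-dimethylnon-3-ene-1,8-diol
Product: 18 (E)-9-iodo-2,6-dimethylnon-6-en-2-ol
Conditions: I2 (1.1 equiv), PPh3 (1.1 equiv), imidazole (1.5 equiv), CH2Cl2, 0 °C, 1 h
Reagents that add atoms: iodine, II
Why: Garegg–Samuelsson (Appel-type) iodination is an SN2 process that takes only the primary carbinol and leaves the tertiary alcohol and the olefin geometry untouched.

**Step 8**
Reactants: 18 (E)-9-iodo-2,6-dimethylnon-6-en-2-ol; 19 lithium acetylide–ethylenediamine complex
Product: 20 (E)-2,6-dimethylundec-6-en-10-yn-2-ol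
Conditions: 19 (3 equiv), DMSO–THF, 0 °C → rt; H2O
Reagents that add atoms: none
Why: This is an SN2 alkylation of acetylide by the primary iodide, with one extra equivalent taken up by the tertiary OH, which returns on work-up.

**Step 9**
Reactants: 20 (E)-2,6-dimethylundec-6-en-10-yn-2-ol
Product: 22 (2E,6E)-3,7,11-trimethyldodeca-2,6-diene-1,11-diol, via alkenylalane 21 (not isolated)
Conditions: AlMe3 (3.5 equiv), Cp2ZrCl2 (25 mol %), CH2Cl2, 0 °C → rt; evaporate; hexane–THF, n-BuLi (2.2 equiv), −78 → 0 °C; (CH2O)n (6 equiv), rt; aq Rochelle salt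
Reagents that add atoms: trimethylaluminium, C[Al](C)C; paraformaldehyde (as formaldehyde), C=O
Why: Negishi Zr-catalysed syn-methylalumination puts Me on C-3' and Al on the terminal carbon cis to it, and the derived alanate adds to formaldehyde with retention, which sets the 2E olefin (>98:2) without touching the 6E one.

**Step 10**
Reactants: 22 (2E,6E)-3,7,11-trimethyldodeca-2,6-diene-1,11-diol; 9 4,5-dihydroxy-6-methoxyisobenzofuran-1(3H)-one
Product: 23 4-hydroxy-5-{[(2E,6E)-11-hydroxy-3,7,11-trimethyldodeca-2,6-dien-1-yl]oxy}-6-methoxyisobenzofuran-1(3H)-one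
Conditions: 9 (1.1 equiv), PPh3 (1.2 equiv), DIAD (1.2 equiv), THF, 0 °C → rt
Reagents that add atoms: none
Why: In this Mitsunobu etherification, only the primary allylic alcohol is activated and it is displaced (SN2, geometry kept) by the more acidic 5-OH, which lies para to the lactone carbonyl, as in the 4-O-selective alkylation of gallates.

**Step 11**
Reactants: 23 hydroxy ether from step 10
Product: 25 farnesylemefuranone F, via bis-acetate 24 (not isolated)
Conditions: Ac2O (5 equiv), Et3N (6 equiv), DMAP (0.5 equiv), CH2Cl2, rt, 36 h; then MeOH, K2CO3 (0.2 equiv), 0 °C, 30 min; aq NH4Cl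
Reagents that add atoms: acetic anhydride, CC(=O)OC(C)=O
Why: DMAP-catalysed (Steglich-type) acetylation takes both the tertiary alcohol and the phenol, and brief transesterification then removes only the far more electrophilic aryl acetate.

**Compound list**
1 | p-cresol | Cc1ccc(O)cc1 | starting material
2 | 2,6-dibromo-4-methylphenol | Cc1cc(Br)c(O)c(Br)c1 | intermediate (not isolated)
3 | 2,6-dibromo-4-(dibromomethyl)phenol | BrC(Br)c1cc(Br)c(O)c(Br)c1 | intermediate (not isolated)
4 | 3,5-dibromo-4-hydroxybenzaldehyde | O=Cc1cc(Br)c(O)c(Br)c1 | intermediate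
5 | syringaldehyde | COc1cc(C=O)cc(OC)c1O | intermediate
6 | 3,4-dihydroxy-5-methoxybenzaldehyde | COc1cc(C=O)cc(O)c1O | intermediate
7 | 3,4-dihydroxy-2-(hydroxymethyl)-5-methoxybenzaldehyde | COc1cc(C=O)c(CO)c(O)c1O | intermediate (not isolated)
8 | 6-methoxy-1,3-dihydroisobenzofuran-1,4,5-triol (racemic lactol) | COc1cc2c(c(O)c1O)COC2O | intermediate (not isolated)
9 | 4,5-dihydroxy-6-methoxyisobenzofuran-1(3H)-one | COc1cc2c(c(O)c1O)COC2=O | intermediate
10 | 5-chloropentan-2-one | CC(=O)CCCCl | starting material
11 | 5-chloro-2-methylpentan-2-ol | CC(C)(O)CCCCl | intermediate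
12 | 2,3-dihydrofuran | C1CC=CO1 | starting material
13 | lithium 5-lithio-2-methylpentan-2-olate | [Li]CCCC(C)(C)O[Li] | intermediate (not isolated)
14 | 5-lithio-2,3-dihydrofuran | [Li]C1=CCCO1 | intermediate (not isolated)
15 | lithium (4,5-dihydrofuran-2-yl)[4-(lithiooxy)-4-methylpentyl]cuprate | [Li+].[Li]OC(C)(C)CCC[Cu-]C1=CCCO1 | intermediate (not isolated)
16 | (Z)-[1,8-bis(lithiooxy)-8-methylnon-3-en-4-yl]copper (Cu cis to the CH2CH2OLi arm) | [Li]OCC/C=C(\[Cu])CCCC(C)(C)O[Li] | intermediate (not isolated)
17 | (E)-4,8-dimethylnon-3-ene-1,8-diol | OCC/C=C(\C)CCCC(C)(C)O | intermediate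
18 | (E)-9-iodo-2,6-dimethylnon-6-en-2-ol | ICC/C=C(\C)CCCC(C)(C)O | intermediate
19 | lithium acetylide–ethylenediamine complex | [Li]C#C.NCCN | starting material
20 | (E)-2,6-dimethylundec-6-en-10-yn-2-ol | C#CCC/C=C(\C)CCCC(C)(C)O | intermediate
21 | (1E,5E)-alkenyl(dimethyl)alane, tertiary O as OAlMe2 (Al cis to the new CH3) | C[Al](C)/C=C(\C)CC/C=C(\C)CCCC(C)(C)O[Al](C)C | intermediate (not isolated)
22 | (2E,6E)-3,7,11-trimethyldodeca-2,6-diene-1,11-diol | OC/C=C(\C)CC/C=C(\C)CCCC(C)(C)O | intermediate
23 | 4-hydroxy-5-{[(2E,6E)-11-hydroxy-3,7,11-trimethyldodeca-2,6-dien-1-yl]oxy}-6-methoxyisobenzofuran-1(3H)-one | COc1cc2c(c(O)c1OC/C=C(\C)CC/C=C(\C)CCCC(C)(C)O)COC2=O | intermediate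
24 | 5-{[(2E,6E)-11-acetoxy-3,7,11-trimethyldodeca-2,6-dien-1-yl]oxy}-6-methoxy-1-oxo-1,3-dihydroisobenzofuran-4-yl acetate | COc1cc2c(c(OC(C)=O)c1OC/C=C(\C)CC/C=C(\C)CCCC(C)(C)OC(C)=O)COC2=O | intermediate (not isolated)
25 | farnesylemefuranone F | COc1cc2c(c(O)c1OC/C=C(\C)CC/C=C(\C)CCCC(C)(C)OC(C)=O)COC2=O | target

**Total steps:** 11. **Longest linear sequence:** 7 (10 → 25, steps 5–11). The arene branch is 4 steps plus 2 shared steps.

**Steps most likely to fail**

Risk 1, step 4 (the new step). The reaction may stop at the dialdehyde, lose material through o-quinone-methide oligomers, or give some of the isomeric lactone. The fallback uses known chemistry only; it sets out from 5 and comes back at 9. Oxidise 5 with Ag2O in aq NaOH to syringic acid F1, then esterify (MeOH, H2SO4) to methyl syringate F2. Cleave one OMe with AlCl3/pyridine to give methyl 3,4-dihydroxy-5-methoxybenzoate F3. Run the ordinary MgCl2/Et3N/paraformaldehyde ortho-formylation to obtain methyl 2-formyl-3,4-dihydroxy-5-methoxybenzoate F4. Reduce the aldehyde with NaBH4 to methyl 3,4-dihydroxy-2-(hydroxymethyl)-5-methoxybenzoate F5, which lactonises to 9 on acidification. In this sequence the carbonyl position is fixed by the ester before the C1 unit is introduced.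

Risk 2, step 6. The oxido-alkyl dianion may be poorly soluble, the alkyl cuprate may decay before the shift, or 16 may be protonated instead of methylated. The fallback sets out from 11 and comes back at 17. Alkylate 19 with 11 (cat. NaI, DMSO) to give 2-methylhept-6-yn-2-ol F6. Carry out Zr-catalysed methylalumination (AlMe3, Cp2ZrCl2) to the (E)-alkenyl(dimethyl)alane F7. Convert F7 to the alanate with n-BuLi and open oxirane, which gives 17 with the same E geometry by retention at the alkenyl carbon.

Risk 3, step 10. The catechol unit of 9 can tie up the phosphonium species as a cyclic dioxyphosphorane, and some 4-O- or bis-alkylation is possible. The fallback sets out from 22 and comes back at 23. Brominate the primary allylic alcohol (CBr4, PPh3, CH2Cl2, −20 °C) to (6E,10E)-12-bromo-2,6,10-trimethyldodeca-6,10-dien-2-ol F8. Use F8 to alkylate the mono-phenoxide of 9, generated with one equivalent of a weak base (KHCO3, DMF, rt), which deprotonates only the 5-OH.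

**Further compounds**
F1 | step 4 | syringic acid | COc1cc(C(=O)O)cc(OC)c1O
F2 | step 4 | methyl syringate | COC(=O)c1cc(OC)c(O)c(OC)c1
F3 | step 4 | methyl 3,4-dihydroxy-5-methoxybenzoate | COC(=O)c1cc(O)c(O)c(OC)c1
F4 | step 4 | methyl 2-formyl-3,4-dihydroxy-5-methoxybenzoate | COC(=O)c1cc(OC)c(O)c(O)c1C=O
F5 | step 4 | methyl 3,4-dihydroxy-2-(hydroxymethyl)-5-methoxybenzoate | COC(=O)c1cc(OC)c(O)c(O)c1CO
F6 | step 6 | 2-methylhept-6-yn-2-ol | C#CCCCC(C)(C)O
F7 | step 6 | (E)-alkenyl(dimethyl)alane, tertiary O as OAlMe2 | C[Al](C)/C=C(\C)CCCC(C)(C)O[Al](C)C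
F8 | step 10 | (6E,10E)-12-bromo-2,6,10-trimethyldodeca-6,10-dien-2-ol | BrC/C=C(\C)CC/C=C(\C)CCCC(C)(C)O
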